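## Analysis of the target

The target is a briarane-type diterpenoid. A cyclohexenone (ring A: C1, C10–C14) is trans-fused through the C1–C10 bond to a ten-membered carbocycle (C1–C10), and an α-methyl butenolide (O, C19, C17 with methyl C18) is fused across the C7–C8 edge. It has five stereocentres, the quaternary C1 (methyl C15), C10, C14 (OAc), C2 (OBz) and C7 (lactone oxygen), in the configuration 1R,2S,7R,10R,14S, plus the 5Z trisubstituted olefin. The C15 methyl and H10 are trans; the 14-acetoxy group lies on the ring-A face opposite the C15 methyl (axial); O2 is 1,3-syn to O14 across C1. C7 sits 1,6 to C2 on the far side of the medium ring with no neighbouring stereocentre to guide it. Sensitive elements are the α-acetoxy enone (epimerisable C14, acetyl migration once C13 is reduced), two different esters on two hindered carbinols flanking C1, and the C7 hydrogen, which is allylic and vinylogously acidic, so that base can pull C5=C6 into conjugation with the lactone. The difficulty is twofold: closing a ten-membered ring that carries a quaternary carbon, a cis trisubstituted olefin and a fused lactone against entropy and transannular strain, and telling apart three carbonyl-level oxygens (C2, C7, C13). The strategy rests on one feature. C2 and C7 are both oxygenated and are joined by two four-carbon paths (C3–C6 and C8–C9–C10–C1), so the ten-membered ring is the perimeter of two six-membered rings sharing a C2–C7 bond. With ring A this is a hydrophenanthrene whose ring-fusion olefin, once cleaved, leaves carbonyls exactly at C2 and C7.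

## Retrosynthetic reasoning

**C13 carbonyl (39 ⇐ 38 ⇐ 37).** Only the oxidation level at C13 is adjusted at the end: 39 comes from allylic alcohol 38 and this from silyl ether 37. The ring-A enone is withheld because each hydride step on the medium ring (C2 in 28, C7 in 34) would also reduce a cyclohexenone, and an α-acetoxy ketone would not survive the bases used. No skeletal bond is cut; the gain is that ring A is inert for ten steps.

**Butenolide (37 ⇐ 36 ⇐ 34 ⇐ 32 + 33).** The lactone is opened at O–C19 and the C8=C17 bond is cut as an aldol bond, giving the C7 enone as its silyl dienol ether 32 and methyl pyruvate 33. The cut is placed here because C7 is a ketone with a free α-methylene at C8, and 33 brings C17, C18 and C19 at the right oxidation level. Forward, the sequence must add C8 to the keto group of 33, reduce C7 from the correct face, lactonise and dehydrate into conjugation.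

**C2 ester (31 ⇐ 30 ⇐ 29 ⇐ 28).** The benzoate is traced to the C2 ketone of 28. C2 and C7 are both ketones, so they are told apart by their surroundings and not by the reagent: both are reduced (29), and only the allylic C7 carbinol is reoxidised (30). The reduction has to set 2S next to a quaternary carbon, for which catalyst control is chosen.

**C5=C6 olefin (28 ⇐ 27 ⇐ 26 ⇐ 25).** The Z olefin is placed by β-elimination of a C5 acetate through the C7 ketone. This fixes the position of the double bond between C5 and C6 and needs no olefination. Before base is applied, the ring-A enone of 25 is reduced selectively and silylated (26, 27).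

**Ten-membered ring (25 ⇐ 22).** The C2 and C7 carbonyls of 25 are rejoined as the tetrasubstituted C2=C7 olefin of tricycle 22. This replaces a medium-ring cyclisation by the cleavage of a bond shared by two six-membered rings, each made by annulation or inherited from an arene. Forward, the oxidative cleavage must touch C2=C7 only and leave the 1,6-dione intact.

**Ring A (22 ⇐ 21 ⇐ 20 ⇐ 19 ⇐ 18 ⇐ 16 ⇐ 15).** Ring A is given its final pattern before the cleavage. The C12 ketone of 15 is moved to C13 through diosphenol 18 and triflate 19, and the enone 20 is hydroxylated at C14 anti to the angular methyl (21). The enone must already be in place at the cleavage because an isolated ring-A olefin would compete for the oxidant. A later C13 oxygenation with olefin shift would also have to take place on the β face, under the C15 methyl, where the only usable allylic hydrogen lies.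

**Ring C and ring fusion (15 ⇐ 14 ⇐ 13 ⇐ 12 ⇐ 11).** The C5 methyl carbinol and the C2=C7 olefin come from an anisole ring: Birch reduction, enol ether hydrolysis and methyl addition. The same dissolving-metal step sets the trans C1/C10 fusion from the enone of 11.

**Tricycle (11 ⇐ 10 ⇐ 5 + 7; 5 ⇐ 1 + 2).** Ring A is cut at C1–C14 and C10=C11 (Robinson annulation of tetralone 5 with ethyl vinyl ketone 7). The quaternary C1 is set in the Michael step through the imine of 5 with amine 6, and 5 comes from 1 and 2 by enamine methylation. This gives all carbons of the target except C17–C19 and the two ester groups.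

## Alternatives that were turned down

**Alternative 1:** Ring A is cut at C1–C14 and C10–C11, with a temporary dialkylsilylene bridge between O14 and O2. Forward, a 13,14-dioxygenated diene (C11–C14) adds on heating to a C1=C10 enoate and gives the siladioxane-fused silyl enol ether A1.
- For it: one step creates the quaternary C1 and relays configuration between C2, C14, C1 and C10 through a rigid six-membered tether. On this point it is stronger than the chosen route, which sets C2 late by catalyst control and C14 by enolate facial selectivity.
- Against it: the ten-membered ring is untouched. A1 carries only a C10 ester and a two-carbon arm on C2, so the medium ring, the Z olefin and the butenolide still need a later macrocyclisation.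
- Against it: the dienophile is a β,β-disubstituted enoate that must form a quaternary centre, a slow class even when tethered, and C11 is sp3 in A1, so the C11=C12 unsaturation has to be put back.
- Comparison: the chosen route gives up some stereochemical economy on ring A but obtains the medium ring without a cyclisation.

**Alternative 2:** The butenolide and the ten-membered ring are cut together at C7–C8, C17–C19 and C19–O, leaving a C8≡C17 alkyne on the C10 arm and a C7 enal on the C1 arm. Forward, a low-valent metal carbonyl mediator joins alkyne, aldehyde and a carbonyl ligand to give A2.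
- For it: it is the most convergent plan and is stronger in step economy at the end. Ring and lactone form in one operation with C1, C2, C10 and C14 already in place, and it avoids the chosen route's stepwise butenolide construction and its differentiation of C2 from C7.
- Against it: carbonylative alkyne–aldehyde couplings are established where a short tether closes a five- or six-membered ring. Here the metallacycle would have to span a ten-membered ring from a flexible chain.
- Against it: the aldehyde is a Z-enal, less electrophilic and prone to isomerise, whose olefin offers the all-carbon cyclopentenone pathway, and nothing controls C7 in a macrocyclic oxametallacycle.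
- Comparison: the chosen route is longer but uses a ring-forming reaction with close precedent.

**Alternative 3:** The ring-fusion bond C1–C10 is cut, which opens the bicycle to a fourteen-membered carbocycle with a C10=C11–C12=C13(OSi)–C14=C1 trienol ether. Forward, thermal disrotatory 6π closure gives the ring-A dienol ether A3 and the ten-membered ring at once.
- For it: orbital symmetry fixes the C1/C10 relationship from the olefin geometries, the quaternary centre is made without reagents, and ring formation is maximally concise. These are real strengths.
- Against it: the fourteen-membered triene with four defined olefins, one a fully substituted terminus, is as hard to make as the target. Closure onto a tetrasubstituted terminus is slow and competes with sigmatropic hydrogen shifts.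
- Against it: the absolute sense of disrotation must be induced by remote centres at C2 and C7, and A3 still lacks O14 and the lactone oxidation level.
- Comparison: the chosen route sets C1 early by auxiliary control and the trans fusion by dissolving-metal reduction, both predictable, at the price of more functional-group steps.

Key step: step 14

Remark: all intermediates carry the locants of the target skeleton (C1 quaternary with methyl C15; C2–C9 ring members with methyl C16 on C5; C10 fusion CH; C11–C14 ring A with methyl C20 on C11; C17/C18/C19 lactone carbons), and α means the ring-A face opposite the C15 methyl. Centres formed without control and later destroyed (C5 in 14–27, C13 in 16 and 26–38, C8/C17 in 34–36) are written without configuration.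

## Route

Step 1
Reactants: 1 6-methoxy-2-tetralone; 2 iodomethane
Product: 5 rac-6-methoxy-1-methyl-2-tetralone, via pyrrolidine enamine 3 (not isolated), via methylated iminium iodide 4 (not isolated)
Conditions: pyrrolidine, PhH, reflux (Dean–Stark); MeI, 1,4-dioxane, reflux; H2O, AcOH/NaOAc, rt
Reagents that add atoms: iodomethane, CI; water, O
Why: Stork enamine alkylation; the 2-tetralone enamine is the aryl-conjugated Δ1 isomer, so monomethylation occurs at benzylic C1 and hydrolysis returns the ketone; the new centre is racemic and is resolved dynamically in step 2.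

Step 2
Reactants: 5 rac-6-methoxy-1-methyl-2-tetralone; 6 (S)-1-phenylethylamine; 7 ethyl vinyl ketone
Product: 10 (S)-6-methoxy-1-methyl-1-(3-oxopentyl)-3,4-dihydronaphthalen-2(1H)-one, via chiral enamine 8 (not isolated), via Michael adduct imine 9 (not isolated)
Conditions: 6, TsOH (cat.), PhMe, reflux (Dean–Stark); 7, THF, rt; 20% aq. AcOH, rt
Reagents that add atoms: ethyl vinyl ketone, CCC(=O)C=C; water, O
Why: Deracemising Michael addition of a chiral imine; both enantiomers of 5 converge on the more substituted, aryl-conjugated secondary enamine, which adds to the enone in a compact aza-ene-like transition state on the face away from the auxiliary phenyl group; by the topological rule for such imines the (S)-amine should give the C1 configuration of the target.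

Step 3
Reactants: 10 (S)-6-methoxy-1-methyl-1-(3-oxopentyl)-3,4-dihydronaphthalen-2(1H)-one
Product: 11 (4aR)-7-methoxy-1,4a-dimethyl-4,4a,9,10-tetrahydrophenanthren-2(3H)-one (C12 ketone; C10=C11)
Conditions: NaOMe, MeOH, 50 °C
Reagents that add atoms: none
Why: Aldol condensation closing the Robinson annulation; the ethyl CH2 (C11) adds to the C10 carbonyl and dehydration gives the tetrasubstituted enone; the quaternary C1 cannot epimerise.

Step 4
Reactants: 11 tricyclic enone
Product: 12 enol ether carbinol (12β-OH; 11α-methyl; 10α-H; olefins C2=C7 and C4=C5; 5-OMe)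
Conditions: Li, NH3(l)/THF, t-BuOH, −78 → −33 °C; then MeOH, NH4Cl
Reagents that add atoms: none
Why: One dissolving-metal operation reduces the enone to the trans-fused ring (C10 protonated anti to the angular methyl, C11 methyl equatorial), reduces the freed C12 ketone to the equatorial alcohol, which keeps it apart from the later C5 ketone, and converts the anisole by Birch reduction into the 2,5-dihydro enol ether, leaving the tetrasubstituted C2=C7 olefin.

Step 5
Reactants: 12 enol ether carbinol
Product: 13 β,γ-unsaturated 5-ketone (12β-OH; C2=C7)
Conditions: (CO2H)2·2H2O, MeOH/THF/H2O, rt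
Reagents that add atoms: water, O
Why: Mild hydrolysis of the methyl enol ether; oxalic acid is too weak to move C2=C7 into conjugation, as known for Birch-derived 3-cyclohexenones.

Step 6
Reactants: 13 β,γ-unsaturated 5-ketone
Product: 14 5,12β-diol (5-methyl carbinol; both C5 epimers)
Conditions: MeLi, CeCl3 (anhydrous), THF, −78 °C
Reagents that add atoms: methyllithium, C[Li]
Why: Organocerium 1,2-addition avoids enolisation of the doubly activated C6 methylene; the remote ring offers no facial bias, so C5 forms as both epimers, which is harmless because C5 becomes sp2 in step 16.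

Step 7
Reactants: 14 5,12β-diol
Product: 15 12-ketone (5-OH; 11α-methyl; C2=C7)
Conditions: Dess–Martin periodinane, NaHCO3, CH2Cl2, rt
Reagents that add atoms: none
Why: Dess–Martin oxidation of the only secondary carbinol; the tertiary C5 alcohol and the tetrasubstituted olefin are inert.

Step 8
Reactants: 15 12-ketone
Product: 16 13-hydroxy-12-ketone
Conditions: LiN(i-Pr)2 (2.2 equiv), THF, −78 °C; 2-(phenylsulfonyl)-3-phenyloxaziridine, −78 °C; NH4Cl
Reagents that add atoms: 2-(phenylsulfonyl)-3-phenyloxaziridine, O=S(=O)(c1ccccc1)N1OC1c1ccccc1
Why: Kinetic deprotonation at the C13 methylene (not the C11 methine) after the first equivalent of base is taken by the C5 hydroxyl, then Davis enolate hydroxylation; the C13 configuration is irrelevant since it is oxidised next.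

Step 9
Reactants: 16 13-hydroxy-12-ketone
Product: 18 diosphenol (12-hydroxy-11-en-13-one), via 12,13-dione 17 (not isolated)
Conditions: Dess–Martin periodinane, CH2Cl2, rt; then Et3N (cat.), rt
Reagents that add atoms: none
Why: Oxidation of the acyloin to the 1,2-dione, which enolises toward the more substituted carbon (C11) as 3-alkylcyclohexane-1,2-diones do, leaving the carbonyl at C13 and erasing the C11 centre.

Step 10
Reactants: 18 diosphenol
Product: 19 enol triflate (12-triflyloxy-11-en-13-one)
Conditions: PhNTf2, Et3N, DMAP (cat.), CH2Cl2, 0 °C → rt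
Reagents that add atoms: N-phenylbis(trifluoromethanesulfonimide), O=S(=O)(N(c1ccccc1)S(=O)(=O)C(F)(F)F)C(F)(F)F
Why: O-Sulfonylation of the acidic enol hydroxyl; the non-acidic tertiary C5 alcohol is not triflated under amine base.

Step 11
Reactants: 19 enol triflate
Product: 20 transposed enone (13-oxo; C11=C12; 5-OH; C2=C7)
Conditions: Pd(OAc)2 (5 mol%), PPh3, HCO2H, n-Bu3N, DMF, 60 °C
Reagents that add atoms: none
Why: Palladium-catalysed formate reduction of a vinyl triflate (oxidative addition, formate exchange, decarboxylation, reductive elimination) completes the 1,2-carbonyl transposition from C12 to C13.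

Step 12
Reactants: 20 transposed enone
Product: 21 14α-hydroxy enone (14S)
Conditions: LiN(i-Pr)2 (2.2 equiv), THF, −78 °C; 2-(phenylsulfonyl)-3-phenyloxaziridine; NH4Cl
Reagents that add atoms: 2-(phenylsulfonyl)-3-phenyloxaziridine, O=S(=O)(c1ccccc1)N1OC1c1ccccc1
Why: Kinetic α′-deprotonation at C14 gives the cross-conjugated dienolate, and Davis hydroxylation occurs axially on the face opposite the adjacent axial C15 methyl, so stereoelectronic and steric preferences both lead to 14α-OH.

Step 13
Reactants: 21 14α-hydroxy enone
Product: 22 5,14α-diacetoxy-13-oxo tricycle (C11=C12; C2=C7)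
Conditions: Ac2O, DMAP, Et3N, CH2Cl2, rt → 40 °C
Reagents that add atoms: acetic anhydride, CC(=O)OC(C)=O
Why: DMAP-catalysed acetylation of the secondary ketol hydroxyl and, on warming, of the tertiary C5 hydroxyl; the C14 acetate is the one in the target and the C5 acetate is the leaving group for step 16.

Step 14
Reactants: 22 5,14α-diacetoxy-13-oxo tricycle
Product: 25 ring-A-fused cyclodecane-2,7-dione (5,14α-diacetoxy-11-ene-2,7,13-trione), via primary ozonide 23 (not isolated), via secondary ozonide 24 (not isolated)
Conditions: O3, CH2Cl2, NaHCO3, Sudan Red 7B (trace), −78 °C; then Me2S, −78 °C → rt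
Reagents that add atoms: ozone, [O-][O+]=O
Why: Ozone adds as a 1,3-dipole across the electron-rich tetrasubstituted C2=C7 bond to give primary ozonide 23, which cycloreverts to a ketone and a carbonyl oxide held in the same molecule and recloses to the bridged 1,2,4-trioxolane 24; dimethyl sulfide reduces the peroxide and releases both ketones. The closest known reaction type is the ozonolysis of the central double bond of 9,10-octalins and Birch-derived hexahydronaphthalenes to cyclodecane-1,6-diones. The ten-membered ring is not closed by a bond-forming cyclisation: it appears when the bond shared by rings B and C is cut, which merges two six-membered rings into their ten-membered perimeter. No stereocentre is created, and C1 (quaternary), C10 and C14 lie outside the reacting bond and keep their configuration. The step needs chemoselectivity for C2=C7 over C11=C12, which is secured because the latter is an enone π bond deactivated toward the electrophilic dipole and is monitored by a dye that bleaches only after the tetraalkyl olefin is consumed. It also needs the 1,6-dione to survive, so the work-up is cold, reductive and buffered: acid or base would start transannular aldolisation between C3 or C8 and the opposite carbonyl, and base would eliminate the C5 acetate too early.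

Step 15
Reactants: 25 ring-A-fused cyclodecane-2,7-dione
Product: 26 13-hydroxy-2,7-dione (C11=C12; either C13 epimer)
Conditions: NaBH4, CeCl3·7H2O, MeOH, −78 °C; then acetone, AcOH
Reagents that add atoms: none
Why: Luche 1,2-reduction picks the cyclohexenone over the two saturated medium-ring ketones, which are slow to rehybridise (transannular strain; C2 also neopentyl); this masks ring A for the later hydride and base steps, and the C13 configuration is irrelevant since it is reoxidised in step 25.

Step 16
Reactants: 26 13-hydroxy-2,7-dione
Product: 28 13-OTBS (5Z)-5-ene-2,7-dione, via TBS ether 27 (not isolated)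
Conditions: TBSOTf, 2,6-lutidine, CH2Cl2, −78 °C; then DBU, −20 → 0 °C
Reagents that add atoms: tert-butyldimethylsilyl triflate, CC(C)(C)[Si](C)(C)OS(=O)(=O)C(F)(F)F
Why: Silylation stops acetyl migration from O14 to O13; DBU then effects E1cB loss of the tertiary β-acetoxy group through the C6 enolate of the C7 ketone, which places the olefin at C5=C6, and the in-ring cis (5Z) enone is the expected geometry for a ten-membered ring; short cold contact with base limits transannular aldolisation.

Step 17
Reactants: 28 13-OTBS (5Z)-5-ene-2,7-dione
Product: 29 (2S)-2,7-diol (either C7 epimer)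
Conditions: (R)-Me-CBS oxazaborolidine (1 equiv), catecholborane, PhMe, −40 → 0 °C; then MeOH, aq. NaHCO3
Reagents that add atoms: none
Why: Corey–Bakshi–Shibata reduction; the C2 ketone lies between a quaternary carbon (large) and a methylene (small), the best-behaved ketone class for this catalyst, and the (R)-catalyst should deliver hydride to give 2S; the C7 enone is reduced as well and restored in step 18, and catecholborane leaves the esters and olefins alone.

Step 18
Reactants: 29 (2S)-2,7-diol
Product: 30 (2S)-2-hydroxy-(5Z)-5-en-7-one
Conditions: MnO2, CH2Cl2, rt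
Reagents that add atoms: none
Why: MnO2 oxidises only the allylic C7 carbinol, so the two ring carbonyls of 28 are told apart by their surroundings; the saturated neopentyl C2 carbinol is untouched.

Step 19
Reactants: 30 (2S)-2-hydroxy-(5Z)-5-en-7-one
Product: 31 2-benzoate of the (5Z)-5-en-7-one
Conditions: BzCl, DMAP, pyridine, 40 °C
Reagents that add atoms: benzoyl chloride, O=C(Cl)c1ccccc1
Why: DMAP-catalysed acylation of the only free hydroxyl; warming overcomes the hindrance next to C1.

Step 20
Reactants: 31 2-benzoate of the (5Z)-5-en-7-one
Product: 32 7-trimethylsilyloxy-5,7-diene (silyl dienol ether; C7=C8)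
Conditions: TMSOTf, Et3N, CH2Cl2, 0 °C
Reagents that add atoms: trimethylsilyl triflate, C[Si](C)(C)OS(=O)(=O)C(F)(F)F
Why: Soft enolisation of the single ketone at its α′ methylene (C8) gives the cross-conjugated 2-silyloxy diene; no strong base is used, so the acetate and benzoate are safe.

Step 21
Reactants: 32 silyl dienol ether; 33 methyl pyruvate
Product: 34 C8 aldol adduct (8-[2-hydroxy-1-methoxy-1-oxopropan-2-yl]-(5Z)-5-en-7-one; C8 and C17 mixtures)
Conditions: 33, Cu(OTf)2 / 2,2'-isopropylidenebis[(4S)-4-tert-butyl-2-oxazoline] (10 mol%), CH2Cl2, −78 °C; then 1 M HCl, THF, 0 °C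
Reagents that add atoms: methyl pyruvate, CC(=O)C(=O)OC
Why: Mukaiyama aldol addition; the enol-ether terminus C8 attacks the keto group of the chelated pyruvate to form C8–C17 and regenerate the C7 enone; the two new centres form as mixtures and both vanish in step 23.

Step 22
Reactants: 34 C8 aldol adduct
Product: 36 17-hydroxy γ-lactone (7R; C7–O–C19), via hydroxy ester 35 (not isolated)
Conditions: NaBH4, CeCl3·7H2O, MeOH, −78 → 0 °C
Reagents that add atoms: none
Why: Luche 1,2-reduction of the only ketone, then 5-exo lactonisation of the allylic alkoxide onto the neighbouring methyl ester; C7 is set by hydride delivery from the exposed outer face of the ten-membered enone, expected but not assured to give 7R, and is the least secure stereochemical call of the route.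

Step 23
Reactants: 36 17-hydroxy γ-lactone
Product: 37 13-OTBS butenolide (C8=C17)
Conditions: SOCl2, pyridine, CH2Cl2, 0 °C
Reagents that add atoms: none
Why: Dehydration of the tertiary α-hydroxy lactone through its chlorosulfite; Zaitsev elimination toward C8–H gives the tetrasubstituted conjugated butenolide and removes both uncontrolled centres; pyridine is too weak to deprotonate C7.

Step 24
Reactants: 37 13-OTBS butenolide
Product: 38 13-hydroxy butenolide
Conditions: HF·pyridine, pyridine/THF, 0 °C → rt
Reagents that add atoms: none
Why: Buffered fluoride cleavage of the secondary silyl ether; the esters and the lactone are stable and the medium is not basic enough for acetyl migration or C7 deprotonation.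

Step 25
Reactants: 38 13-hydroxy butenolide
Product: 39 CNP0194180.3 (target)
Conditions: Dess–Martin periodinane, NaHCO3, CH2Cl2, 0 °C → rt
Reagents that add atoms: none
Why: Dess–Martin oxidation of the allylic alcohol returns the C13 enone under non-basic conditions, so C14 and C7 are not epimerised and C5=C6 stays out of conjugation.

## Compound list

1 | 6-methoxy-2-tetralone | COc1ccc2CC(=O)CCc2c1 | starting material
2 | iodomethane | CI | starting material
3 | pyrrolidine enamine of 1 | COc1ccc2C=C(N3CCCC3)CCc2c1 | intermediate
4 | C1-methylated iminium iodide | COc1ccc2C(C)C(=[N+]3CCCC3)CCc2c1.[I-] | intermediate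
5 | rac-6-methoxy-1-methyl-2-tetralone | COc1ccc2C(C)C(=O)CCc2c1 | intermediate
6 | (S)-1-phenylethylamine | C[C@H](N)c1ccccc1 | starting material
7 | ethyl vinyl ketone | CCC(=O)C=C | starting material
8 | secondary enamine of 5 with 6 | COc1ccc2C(C)=C(N[C@@H](C)c3ccccc3)CCc2c1 | intermediate
9 | Michael adduct imine | CCC(=O)CC[C@]1(C)C(=N[C@@H](C)c2ccccc2)CCc2cc(OC)ccc21 | intermediate
10 | (S)-6-methoxy-1-methyl-1-(3-oxopentyl)-3,4-dihydronaphthalen-2(1H)-one | CCC(=O)CC[C@]1(C)C(=O)CCc2cc(OC)ccc21 | intermediate
11 | (4aR)-7-methoxy-1,4a-dimethyl-4,4a,9,10-tetrahydrophenanthren-2(3H)-one | CC1=C2CCc3cc(OC)ccc3[C@]2(C)CCC1=O | intermediate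
12 | enol ether carbinol (12β-OH, 11α-methyl, 10α-H, C2=C7, C4=C5, 5-OMe) | C1C[C@@H](O)[C@H](C)[C@H]2CCC3=C(CC=C(OC)C3)[C@@]21C | intermediate
13 | β,γ-unsaturated 5-ketone, 12β-ol | C1C[C@@H](O)[C@H](C)[C@H]2CCC3=C(CCC(=O)C3)[C@@]21C | intermediate
14 | 5,12β-diol (C5 epimers) | C1C[C@@H](O)[C@H](C)[C@H]2CCC3=C(CCC(C)(O)C3)[C@@]21C | intermediate
15 | 12-ketone, 5-ol | C1CC(=O)[C@H](C)[C@H]2CCC3=C(CCC(C)(O)C3)[C@@]21C | intermediate
16 | 13-hydroxy-12-ketone | C1C(O)C(=O)[C@H](C)[C@H]2CCC3=C(CCC(C)(O)C3)[C@@]21C | intermediate
17 | 12,13-dione | C1C(=O)C(=O)[C@H](C)[C@H]2CCC3=C(CCC(C)(O)C3)[C@@]21C | intermediate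
18 | diosphenol (12-hydroxy-11-en-13-one) | C1C(=O)C(O)=C(C)[C@H]2CCC3=C(CCC(C)(O)C3)[C@@]21C | intermediate
19 | enol triflate (12-triflyloxy-11-en-13-one) | C1C(=O)C(OS(=O)(=O)C(F)(F)F)=C(C)[C@H]2CCC3=C(CCC(C)(O)C3)[C@@]21C | intermediate
20 | transposed enone (13-oxo, C11=C12, 5-OH) | C1C(=O)C=C(C)[C@H]2CCC3=C(CCC(C)(O)C3)[C@@]21C | intermediate
21 | 14α-hydroxy enone | O[C@@H]1C(=O)C=C(C)[C@H]2CCC3=C(CCC(C)(O)C3)[C@@]21C | intermediate
22 | 5,14α-diacetoxy-13-oxo tricycle with C2=C7 (ozonolysis substrate) | CC(=O)O[C@@H]1C(=O)C=C(C)[C@H]2CCC3=C(CCC(C)(OC(C)=O)C3)[C@@]21C | intermediate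
23 | primary ozonide (1,2,3-trioxolane on C2/C7) | CC(=O)O[C@@H]1C(=O)C=C(C)[C@H]2CCC34CC(C)(OC(C)=O)CCC3(OOO4)[C@@]21C | intermediate
24 | secondary ozonide (1,2,4-trioxolane bridging C2 and C7) | CC(=O)O[C@@H]1C(=O)C=C(C)[C@H]2CCC3(O4)CC(C)(OC(C)=O)CCC4(OO3)[C@@]21C | intermediate
25 | ring-A-fused cyclodecane-2,7-dione (5,14α-diacetoxy-11-ene-2,7,13-trione) | CC(=O)O[C@@H]1C(=O)C=C(C)[C@H]2CCC(=O)CC(C)(OC(C)=O)CCC(=O)[C@@]21C | intermediate
26 | 13-hydroxy-2,7-dione | CC(=O)O[C@@H]1C(O)C=C(C)[C@H]2CCC(=O)CC(C)(OC(C)=O)CCC(=O)[C@@]21C | intermediate
27 | 13-OTBS 2,7-dione with 5-OAc | CC(=O)O[C@@H]1C(O[Si](C)(C)C(C)(C)C)C=C(C)[C@H]2CCC(=O)CC(C)(OC(C)=O)CCC(=O)[C@@]21C | intermediate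
28 | 13-OTBS (5Z)-5-ene-2,7-dione | CC(=O)O[C@@H]1C(O[Si](C)(C)C(C)(C)C)C=C(C)[C@H]2CCC(=O)/C=C(/C)CCC(=O)[C@@]21C | intermediate
29 | (2S)-2,7-diol | CC(=O)O[C@@H]1C(O[Si](C)(C)C(C)(C)C)C=C(C)[C@H]2CCC(O)/C=C(/C)CC[C@H](O)[C@@]21C | intermediate
30 | (2S)-2-hydroxy-(5Z)-5-en-7-one | CC(=O)O[C@@H]1C(O[Si](C)(C)C(C)(C)C)C=C(C)[C@H]2CCC(=O)/C=C(/C)CC[C@H](O)[C@@]21C | intermediate
31 | 2-benzoate of the (5Z)-5-en-7-one | CC(=O)O[C@@H]1C(O[Si](C)(C)C(C)(C)C)C=C(C)[C@H]2CCC(=O)/C=C(/C)CC[C@H](OC(=O)c3ccccc3)[C@@]21C | intermediate
32 | 7-trimethylsilyloxy-5,7-diene | CC(=O)O[C@@H]1C(O[Si](C)(C)C(C)(C)C)C=C(C)[C@H]2CC=C(O[Si](C)(C)C)/C=C(/C)CC[C@H](OC(=O)c3ccccc3)[C@@]21C | intermediate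
33 | methyl pyruvate | CC(=O)C(=O)OC | starting material
34 | C8 aldol adduct | CC(=O)O[C@@H]1C(O[Si](C)(C)C(C)(C)C)C=C(C)[C@H]2CC(C(C)(O)C(=O)OC)C(=O)/C=C(/C)CC[C@H](OC(=O)c3ccccc3)[C@@]21C | intermediate
35 | 7-hydroxy ester | CC(=O)O[C@@H]1C(O[Si](C)(C)C(C)(C)C)C=C(C)[C@H]2CC(C(C)(O)C(=O)OC)[C@H](O)/C=C(/C)CC[C@H](OC(=O)c3ccccc3)[C@@]21C | intermediate
36 | 17-hydroxy γ-lactone | CC(=O)O[C@@H]1C(O[Si](C)(C)C(C)(C)C)C=C(C)[C@H]2CC3C(C)(O)C(=O)O[C@@H]3/C=C(/C)CC[C@H](OC(=O)c3ccccc3)[C@@]21C | intermediate
37 | 13-OTBS butenolide | CC(=O)O[C@@H]1C(O[Si](C)(C)C(C)(C)C)C=C(C)[C@H]2CC3=C(C)C(=O)O[C@@H]3/C=C(/C)CC[C@H](OC(=O)c3ccccc3)[C@@]21C | intermediate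
38 | 13-hydroxy butenolide | CC(=O)O[C@@H]1C(O)C=C(C)[C@H]2CC3=C(C)C(=O)O[C@@H]3/C=C(/C)CC[C@H](OC(=O)c3ccccc3)[C@@]21C | intermediate
39 | CNP0194180.3, (1R,2S,5Z,7R,10R,14S)-14-acetoxy-2-benzoyloxy-13-oxo-5,8(17),11-triene 7,19-lactone | CC(=O)O[C@@H]1C(=O)C=C(C)[C@H]2CC3=C(C)C(=O)O[C@@H]3/C=C(/C)CC[C@H](OC(=O)c3ccccc3)[C@@]21C | target

## Step count and least certain steps

Total: 25 steps, all in one line; the longest linear sequence is 25 steps from 1 (13 before the key step, 11 after it).

**Step 14 (key step).** The congested C2 terminus next to the quaternary C1 may divert the ozonide pathway toward epoxide formation or over-oxidation. The 1,6-dione 25 may also collapse by transannular aldolisation during work-up, a known tendency of cyclodecane-1,6-diones. Fallback: from 22, peracid epoxidation (mCPBA, NaHCO3, CH2Cl2), which also selects the electron-rich olefin, gives the 2,7-epoxide F1. Periodic acid (H5IO6, aq. THF) then opens and cleaves it in one pot to return to 25.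

**Step 16.** Base on a ring that still holds two ketones may trigger transannular aldolisation. Dienolate equilibration may also move the new double bond out of conjugation or scramble its geometry, a common drift in medium-ring enones. Fallback: from 26, silylate only and isolate 27, then reduce both ring ketones with the reagent system of step 17 to the 13-OTBS 2,7-diol F2. Reoxidise the unhindered C7 carbinol selectively (TEMPO, PhI(OAc)2) to the 2-hydroxy-7-ketone F3, benzoylate to the 5-acetoxy 2-benzoate F4, and only then eliminate with DBU, now with a single ring carbonyl. This rejoins the route at 31.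

**Step 17.** The neopentyl medium-ring ketone may react sluggishly, and the conformational bias of the ring may override the catalyst, giving poor or reversed facial selectivity at C2. Fallback: from 28, reduce under substrate control (NaBH4, CeCl3·7H2O) and accept the ring's preference. If this is the 2-epimeric diol F5, MnO2 gives the 2-epi hydroxy enone F6, and Mitsunobu esterification with benzoic acid (PPh3, diisopropyl azodicarboxylate) installs the benzoate with inversion, rejoining at 31.

**Step 22.** Facial selectivity of hydride delivery to the flexible ten-membered enone cannot be predicted with confidence, the more so as C8 is a mixture, so the 7-epimer may dominate. Fallback: from 34, replace substrate control by catalyst control and reduce with Me-CBS oxazaborolidine and catecholborane, using whichever catalyst antipode matches. Lactonisation follows as before to 36, and the fallback makes no new compound (F0).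

**Step 23.** In diastereomers of 36 that lack a C8 hydrogen antiperiplanar to the leaving group, elimination may run toward the C18 methyl and give the exocyclic isomer. Fallback: from 36, accept this outcome and isomerise the α-methylene lactone F7 into conjugation with RhCl3·3H2O (cat.) in EtOH at 60 °C. The tetrasubstituted butenolide is the thermodynamic isomer, and the route is rejoined at 37.

## Further compounds

F1 | step 14 | 2,7-epoxide of 22 | CC(=O)O[C@@H]1C(=O)C=C(C)[C@H]2CCC34CC(C)(OC(C)=O)CCC3(O4)[C@@]21C
F2 | step 16 | 13-OTBS 5-acetoxy (2S)-2,7-diol | CC(=O)O[C@@H]1C(O[Si](C)(C)C(C)(C)C)C=C(C)[C@H]2CCC(O)CC(C)(OC(C)=O)CC[C@H](O)[C@@]21C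
F3 | step 16 | 13-OTBS 5-acetoxy (2S)-2-hydroxy-7-ketone | CC(=O)O[C@@H]1C(O[Si](C)(C)C(C)(C)C)C=C(C)[C@H]2CCC(=O)CC(C)(OC(C)=O)CC[C@H](O)[C@@]21C
F4 | step 16 | 13-OTBS 5-acetoxy 2-benzoyloxy-7-ketone | CC(=O)O[C@@H]1C(O[Si](C)(C)C(C)(C)C)C=C(C)[C@H]2CCC(=O)CC(C)(OC(C)=O)CC[C@H](OC(=O)c3ccccc3)[C@@]21C
F5 | step 17 | 2-epi-2,7-diol | CC(=O)O[C@@H]1C(O[Si](C)(C)C(C)(C)C)C=C(C)[C@H]2CCC(O)/C=C(/C)CC[C@@H](O)[C@@]21C
F6 | step 17 | 2-epi-2-hydroxy-(5Z)-5-en-7-one | CC(=O)O[C@@H]1C(O[Si](C)(C)C(C)(C)C)C=C(C)[C@H]2CCC(=O)/C=C(/C)CC[C@@H](O)[C@@]21C
F0 | step 22 | none | none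
F7 | step 23 | 13-OTBS α-methylene γ-lactone (C17=C18 exocyclic) | CC(=O)O[C@@H]1C(O[Si](C)(C)C(C)(C)C)C=C(C)[C@H]2CC3C(=C)C(=O)O[C@@H]3/C=C(/C)CC[C@H](OC(=O)c3ccccc3)[C@@]21C
A1 | alternative 1 | ring A silyl enol ether fused to a siladioxane (tethered cycloadduct) | O1[C@@H]2C(O[Si](C)(C)C(C)(C)C)=C[C@H](C)[C@@H](C(=O)OC)[C@]2(C)[C@H](CCOCc3ccc(OC)cc3)O[Si]1(C(C)C)C(C)C
A2 | alternative 2 | 13-O-silyl tricyclic butenolide | CC(=O)O[C@@H]1[C@@H](O[Si](C)(C)C(C)(C)C)C=C(C)[C@H]2CC3=C(C)C(=O)O[C@@H]3/C=C(/C)CC[C@H](OC(=O)c3ccccc3)[C@@]21C
A3 | alternative 3 | bicyclic ring A silyl dienol ether | C1=C(O[Si](CC)(CC)CC)C=C(C)[C@H]2CC(OC)(OC)[C@H](OCc3ccc(OC)cc3)/C=C(/C)CC[C@H](O[Si](C)(C)C(C)(C)C)[C@@]21C
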